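**Plan**
- Retrosynthesis: the three phenols (5-OH, 7-OH, 3'-OH) are masked as benzyl ethers, then ring C of the isoflavone is cut at O1–C8a and C4–C4a in a single operation.
- Enabling feature: ring A (C4a, C5, C6, C7, C8, C8a) carries oxygen on C5, C7 and C8a, a 1,3,5 pattern. The matching 3,5-bis(benzyloxy)benzyne is polarised by the benzyloxy group beside the triple bond, so O1 enters at C8a and the acyl carbon C4 at C4a.
- The C2–C3–C4 unit, with ring B already on C3, is an ethyl 2-aryl-3-hydroxyacrylate. It comes from the ring B aldehyde and ethyl diazoacetate by an acid-catalysed 1,2-aryl shift, which also makes the crowded C3–C1' bond.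
- Forward: aryne precursor from 3,5-bis(benzyloxy)phenol (steps 1–3); acrylate from 2,4,6-trimethoxyphenol (steps 4–6); annulation closes ring C, the only ring formed (step 7); hydrogenolysis frees the phenols (step 8).
- Stereochemistry: the target has no stereocentre. Only the enol geometry matters for ring closure, and it equilibrates under the basic conditions of step 7.

Key step: step 7

Assumption: 3,5-bis(benzyloxy)phenol, 2,4,6-trimethoxyphenol and ethyl diazoacetate are purchased; enol 14 is drawn as its hydrogen-bonded Z form, which is in equilibrium with the aldehyde tautomer.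

Step 1
Reactants: 1 3,5-bis(benzyloxy)phenol
Product: 2 3,5-bis(benzyloxy)phenyl N-isopropylcarbamate
Conditions: i-PrNCO, Et3N (cat.), CH2Cl2, rt
Reagents that add atoms: isopropyl isocyanate, CC(C)N=C=O
Why: Amine-catalysed carbamoylation of an unhindered phenol with an isocyanate is reliable, and the N-monosubstituted carbamate is a strong ortho director that can later be removed with mild base.

Step 2
Reactants: 2 3,5-bis(benzyloxy)phenyl N-isopropylcarbamate
Product: 6 3,5-bis(benzyloxy)-2-(trimethylsilyl)phenyl N-isopropylcarbamate, via N-silylated carbamate 3 (not isolated), via ortho-lithiated N-silyl carbamate 4 (not isolated), via C,N-bis(trimethylsilyl) carbamate 5 (not isolated)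
Conditions: TMSOTf, TMEDA, Et2O, 0 °C to rt; then TMEDA, n-BuLi (2 equiv), −78 °C; then TMSCl, −78 °C to rt; H2O work-up
Reagents that add atoms: chlorotrimethylsilane, C[Si](C)(C)Cl
Why: Directed ortho-metalation: after N-silylation in the flask the carbamate is the strongest director, its two ortho positions are equivalent and each is further acidified by the neighbouring benzyloxy group, so lithiation at −78 °C should occur there rather than between the two ethers or at a benzylic CH2, and TMSCl traps the aryllithium.

Step 3
Reactants: 6 3,5-bis(benzyloxy)-2-(trimethylsilyl)phenyl N-isopropylcarbamate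
Product: 8 3,5-bis(benzyloxy)-2-(trimethylsilyl)phenyl trifluoromethanesulfonate, via 3,5-bis(benzyloxy)-2-(trimethylsilyl)phenol 7 (not isolated)
Conditions: DBU, Et2NH, MeCN, 40 °C; then PhNTf2, rt
Reagents that add atoms: N-phenylbis(trifluoromethanesulfonimide), O=S(=O)(N(c1ccccc1)S(=O)(=O)C(F)(F)F)C(F)(F)F
Why: Base-induced elimination of the N–H carbamate (the isocyanate is captured by Et2NH as a urea) frees the phenoxide, which is triflated in the same pot, a standard one-pot carbamate-to-triflate exchange that avoids handling the acid-sensitive ortho-silylphenol.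

Step 4
Reactants: 9 2,4,6-trimethoxyphenol
Product: 10 2-(benzyloxy)-1,3,5-trimethoxybenzene
Conditions: BnBr, K2CO3, DMF, rt
Reagents that add atoms: benzyl bromide, BrCc1ccccc1
Why: Williamson ether synthesis on a phenoxide; the two flanking methoxy groups do not prevent O-alkylation by a primary benzylic bromide.

Step 5
Reactants: 10 2-(benzyloxy)-1,3,5-trimethoxybenzene
Product: 12 3-(benzyloxy)-2,4,6-trimethoxybenzaldehyde, via aryl iminium salt 11 (not isolated)
Conditions: POCl3, DMF, 0 °C to 50 °C; then ice-water
Reagents that add atoms: N,N-dimethylformamide, CN(C)C=O; water, O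
Why: Vilsmeier–Haack formylation: the two free ring positions are equivalent and each is ortho to two methoxy groups and para to the third, so a single aldehyde should form, and the benzyl ether tolerates the conditions.

Step 6
Reactants: 12 3-(benzyloxy)-2,4,6-trimethoxybenzaldehyde, 13 ethyl diazoacetate
Product: 14 ethyl (Z)-2-[3-(benzyloxy)-2,4,6-trimethoxyphenyl]-3-hydroxyprop-2-enoate
Conditions: HBF4·OEt2 (10 mol%), CH2Cl2, −78 °C to rt
Reagents that add atoms: none
Why: Acid-catalysed aldehyde–diazoacetate homologation with 1,2-aryl shift (the aryl-migration counterpart of the Roskamp reaction): the diazoester adds to the protonated aldehyde, N2 leaves as the very electron-rich trialkoxyaryl group migrates in preference to hydride, and the 2-aryl-3-oxopropanoate is obtained as its chelated Z enol.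

Step 7
Reactants: 8 3,5-bis(benzyloxy)-2-(trimethylsilyl)phenyl trifluoromethanesulfonate, 14 ethyl (Z)-2-[3-(benzyloxy)-2,4,6-trimethoxyphenyl]-3-hydroxyprop-2-enoate
Product: 16 5,7-bis(benzyloxy)-3-[3-(benzyloxy)-2,4,6-trimethoxyphenyl]-4H-chromen-4-one, via 3,5-bis(benzyloxy)benzyne 15 (not isolated)
Conditions: CsF (4 equiv), THF, 65 °C, sealed tube; 8 in slight excess
Reagents that add atoms: none
Why: Proposed new method: CsF deprotonates enol 14 and, by attack at silicon with loss of triflate, turns 8 into aryne 15; the enolate oxygen adds to the aryne carbon remote from the flanking benzyloxy group (future C8a), so the carbanion appears on the carbon next to that group (future C4a), where the C–O dipole stabilises it. This aryl anion sits cis to the ester across the enol ether double bond and attacks the ester carbonyl with loss of ethoxide, so ring C closes by 6-exo-trig acyl substitution and the 4-pyranone forms directly. The closest known reaction type is the CsF-mediated annulation of arynes with salicylate esters to xanthones (O-arylation, then intramolecular acyl substitution); what is new is that an acyclic 2-aryl-3-hydroxyacrylate takes the place of the phenolic ester. No stereocentre is created. Three selectivities are needed: aryne regiochemistry, secured by the inductive effect of the benzyloxy group beside the triple bond; O- rather than C-arylation of the ambident enolate, secured by the 2,6-dimethoxyaryl group that shields both faces of the enolate carbon; and cyclisation ahead of protonation of the aryl anion, secured by the chelated Z geometry (the enolate isomers interconvert) and by THF at 65 °C as a poor proton source.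

Step 8
Reactants: 16 5,7-bis(benzyloxy)-3-[3-(benzyloxy)-2,4,6-trimethoxyphenyl]-4H-chromen-4-one
Product: 17 5,7-dihydroxy-3-(3-hydroxy-2,4,6-trimethoxyphenyl)-4H-chromen-4-one
Conditions: H2 (1 atm), 10% Pd/C, EtOAc–MeOH, rt, stopped once the benzyl ethers are consumed
Reagents that add atoms: none
Why: Catalytic hydrogenolysis of aryl benzyl ethers is routine; the methyl ethers are inert and the trisubstituted, aryl-shielded C2–C3 double bond of the chromone should be reduced much more slowly than the benzyl C–O bonds are cleaved.

**Compound list**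
1 | 3,5-bis(benzyloxy)phenol | Oc1cc(OCc2ccccc2)cc(OCc2ccccc2)c1 | starting material
2 | 3,5-bis(benzyloxy)phenyl N-isopropylcarbamate | CC(C)NC(=O)Oc1cc(OCc2ccccc2)cc(OCc2ccccc2)c1 | intermediate
3 | 3,5-bis(benzyloxy)phenyl N-isopropyl-N-(trimethylsilyl)carbamate | CC(C)N(C(=O)Oc1cc(OCc2ccccc2)cc(OCc2ccccc2)c1)[Si](C)(C)C | intermediate
4 | [2,4-bis(benzyloxy)-6-{[isopropyl(trimethylsilyl)carbamoyl]oxy}phenyl]lithium | CC(C)N(C(=O)Oc1cc(OCc2ccccc2)cc(OCc2ccccc2)c1[Li])[Si](C)(C)C | intermediate
5 | 3,5-bis(benzyloxy)-2-(trimethylsilyl)phenyl N-isopropyl-N-(trimethylsilyl)carbamate | CC(C)N(C(=O)Oc1cc(OCc2ccccc2)cc(OCc2ccccc2)c1[Si](C)(C)C)[Si](C)(C)C | intermediate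
6 | 3,5-bis(benzyloxy)-2-(trimethylsilyl)phenyl N-isopropylcarbamate | CC(C)NC(=O)Oc1cc(OCc2ccccc2)cc(OCc2ccccc2)c1[Si](C)(C)C | intermediate
7 | 3,5-bis(benzyloxy)-2-(trimethylsilyl)phenol (present as its DBU salt) | C[Si](C)(C)c1c(O)cc(OCc2ccccc2)cc1OCc1ccccc1 | intermediate
8 | 3,5-bis(benzyloxy)-2-(trimethylsilyl)phenyl trifluoromethanesulfonate | C[Si](C)(C)c1c(OS(=O)(=O)C(F)(F)F)cc(OCc2ccccc2)cc1OCc1ccccc1 | intermediate
9 | 2,4,6-trimethoxyphenol | COc1cc(OC)c(O)c(OC)c1 | starting material
10 | 2-(benzyloxy)-1,3,5-trimethoxybenzene | COc1cc(OC)c(OCc2ccccc2)c(OC)c1 | intermediate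
11 | N-{[3-(benzyloxy)-2,4,6-trimethoxyphenyl]methylidene}-N-methylmethanaminium dichlorophosphate | C[N+](C)=Cc1c(OC)cc(OC)c(OCc2ccccc2)c1OC.[O-]P(=O)(Cl)Cl | intermediate
12 | 3-(benzyloxy)-2,4,6-trimethoxybenzaldehyde | O=Cc1c(OC)cc(OC)c(OCc2ccccc2)c1OC | intermediate
13 | ethyl diazoacetate | CCOC(=O)C=[N+]=[N-] | starting material
14 | ethyl (Z)-2-[3-(benzyloxy)-2,4,6-trimethoxyphenyl]-3-hydroxyprop-2-enoate | CCOC(=O)/C(=C\O)c1c(OC)cc(OC)c(OCc2ccccc2)c1OC | intermediate
15 | 3,5-bis(benzyloxy)benzyne (3,5-bis(benzyloxy)-1,2-didehydrobenzene) | C1#CC(OCc2ccccc2)=CC(OCc2ccccc2)=C1 | intermediate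
16 | 5,7-bis(benzyloxy)-3-[3-(benzyloxy)-2,4,6-trimethoxyphenyl]-4H-chromen-4-one | O=c1c(-c2c(OC)cc(OC)c(OCc3ccccc3)c2OC)coc2cc(OCc3ccccc3)cc(OCc3ccccc3)c12 | intermediate
17 | 5,7-dihydroxy-3-(3-hydroxy-2,4,6-trimethoxyphenyl)-4H-chromen-4-one (CNP0211564.0) | COc1cc(OC)c(-c2coc3cc(O)cc(O)c3c2=O)c(OC)c1O | target

**Step count**
Total steps: 8. Longest linear sequence: 5 (steps 4, 5, 6, 7, 8; the aryne branch, steps 1, 2, 3, 7, 8, is equally long).

**Steps most likely to fail**

Step 7 (bears the label "Proposed new method:"). The ambident enolate may be arylated at carbon instead of oxygen, after which four-ring closure and fragmentation would follow. Alternatively the aryl anion may be protonated before it reaches the ester, leaving an open aryl enol ether. The fallback uses known chemistry, sets out from 14 and 8 and returns at 16. Enol ester 14 is heated with aqueous NaOH in ethanol, which removes the formyl group by retro-Claisen cleavage and saponifies the ester; acidification should give [3-(benzyloxy)-2,4,6-trimethoxyphenyl]acetic acid F1. F1 and silyl triflate 8 are combined with CsF in THF at 125 °C in a sealed tube. The carboxylate, an oxygen nucleophile with no competing carbon site, adds to aryne 15 at the same remote carbon, and the ortho carbanion takes over the acyl group. This is the known insertion of arynes into the C–O bond of carboxylic acids and should give 1-[2,4-bis(benzyloxy)-6-hydroxyphenyl]-2-[3-(benzyloxy)-2,4,6-trimethoxyphenyl]ethan-1-one F2. Heating F2 with N,N-dimethylformamide dimethyl acetal in toluene should give (E)-1-[2,4-bis(benzyloxy)-6-hydroxyphenyl]-2-[3-(benzyloxy)-2,4,6-trimethoxyphenyl]-3-(dimethylamino)prop-2-en-1-one F3, which closes with loss of dimethylamine to 16. This is the classical deoxybenzoin route to isoflavones: C2 arrives last and ring C is closed in a separate condensation.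

Step 2. A benzylic CH2 of a benzyl ether may be deprotonated and undergo Wittig rearrangement, or metalation may occur between the two benzyloxy groups. The fallback replaces deprotonation by halogen–lithium exchange, sets out from 1 and returns at 8. Phenol 1 is brominated ortho to the hydroxyl group with NBS and catalytic i-Pr2NH in CH2Cl2 at low temperature, the para isomer being removed by chromatography, to give 3,5-bis(benzyloxy)-2-bromophenol F4. Silylation with hexamethyldisilazane in hot THF gives [3,5-bis(benzyloxy)-2-bromophenoxy]trimethylsilane F5. Treatment of F5 with n-BuLi in THF at −100 °C brings about bromine–lithium exchange, followed at once by O-to-C silyl migration (retro-Brook rearrangement) to the lithium phenolate of 7. Addition of Tf2O at −78 °C then gives 8. Because the exchange is far faster than deprotonation, the benzyl ethers are not exposed to a long-lived strong base.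

Step 6. Hydride may migrate instead of the aryl group, which leads to the β-keto ester, or the diazoester may add only sluggishly to the deactivated, doubly ortho-substituted aldehyde. The fallback builds the arylacetate first and adds the formyl carbon by Claisen condensation; it sets out from 12 and returns at 14. Aldehyde 12 is condensed with methyl (methylsulfanyl)methyl sulfoxide (benzyltrimethylammonium hydroxide, THF, reflux) to give 1-(benzyloxy)-2,4,6-trimethoxy-3-[2-(methylsulfanyl)-2-(methylsulfinyl)ethenyl]benzene F6. Treatment of F6 with HCl in ethanol should give ethyl [3-(benzyloxy)-2,4,6-trimethoxyphenyl]acetate F7. Formylation of F7 with NaH and ethyl formate in THF, followed by acidic work-up, gives 14.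

Further compounds
F1 | step 7 | [3-(benzyloxy)-2,4,6-trimethoxyphenyl]acetic acid | OC(=O)Cc1c(OC)cc(OC)c(OCc2ccccc2)c1OC
F2 | step 7 | 1-[2,4-bis(benzyloxy)-6-hydroxyphenyl]-2-[3-(benzyloxy)-2,4,6-trimethoxyphenyl]ethan-1-one | O=C(Cc1c(OC)cc(OC)c(OCc2ccccc2)c1OC)c1c(O)cc(OCc2ccccc2)cc1OCc1ccccc1
F3 | step 7 | (E)-1-[2,4-bis(benzyloxy)-6-hydroxyphenyl]-2-[3-(benzyloxy)-2,4,6-trimethoxyphenyl]-3-(dimethylamino)prop-2-en-1-one | CN(C)/C=C(\c1c(OC)cc(OC)c(OCc2ccccc2)c1OC)C(=O)c1c(O)cc(OCc2ccccc2)cc1OCc1ccccc1
F4 | step 2 | 3,5-bis(benzyloxy)-2-bromophenol | Oc1cc(OCc2ccccc2)cc(OCc2ccccc2)c1Br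
F5 | step 2 | [3,5-bis(benzyloxy)-2-bromophenoxy]trimethylsilane | C[Si](C)(C)Oc1cc(OCc2ccccc2)cc(OCc2ccccc2)c1Br
F6 | step 6 | 1-(benzyloxy)-2,4,6-trimethoxy-3-[2-(methylsulfanyl)-2-(methylsulfinyl)ethenyl]benzene (racemic at sulfur, alkene geometry not controlled) | CSC(=Cc1c(OC)cc(OC)c(OCc2ccccc2)c1OC)S(C)=O
F7 | step 6 | ethyl [3-(benzyloxy)-2,4,6-trimethoxyphenyl]acetate | CCOC(=O)Cc1c(OC)cc(OC)c(OCc2ccccc2)c1OC
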